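Ring C of the flavone is disconnected at O1–C8a and C4–C4a, the two bonds that tie it to ring A. The feature exploited is that C8a (bearing O1) and C4a (bearing the C4 carbonyl) are neighbouring carbons of ring A, and that the C5 oxygen next to C4a can polarize an aryne. In one operation the aryne from silyl triflate 8 should accept the enolate oxygen of α-methoxy β-ketoester 13 at C8a, and the aryl anion left at C4a should then be acylated by the ester, closing the pyranone with the 3-methoxy group in place. Iodination at C6, Sonogashira coupling and a single hydrogenation complete the target.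

Key step: step 5

Remark: the target has no stereocentre. Ketoester 13 is used as the racemate because its only stereocentre becomes sp2 in step 5. Compounds 1, 9, 10 and 22 are taken as purchasable.

Step 1
Reactants: 1 3,5-bis(benzyloxy)phenol
Product: 2 3,5-bis(benzyloxy)phenyl N-(propan-2-yl)carbamate
Conditions: iPrNCO, Et3N (cat.), CH2Cl2, rt
Reagents that add atoms: isopropyl isocyanate, CC(C)N=C=O
Why: Base-catalysed addition of the phenol to the isocyanate (carbamoylation) installs a strong ortho-directing group that can later be removed under mild, non-reducing conditions.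

Step 2
Reactants: 2 3,5-bis(benzyloxy)phenyl N-(propan-2-yl)carbamate
Product: 6 3,5-bis(benzyloxy)-2-(trimethylsilyl)phenyl N-(propan-2-yl)carbamate, via N-silyl carbamate 3 (not isolated), via aryllithium 4 (not isolated), via N-silyl arylsilane 5 (not isolated)
Conditions: TBSOTf, TMEDA, Et2O, 0 °C to rt; n-BuLi, TMEDA, −78 °C; TMSCl, −78 °C to rt; cold aq NaHSO4 (brief)
Reagents that add atoms: chlorotrimethylsilane, C[Si](C)(C)Cl
Why: In-situ N-silylation turns the carbamate into a tertiary directing group, directed ortho-metalation should then occur at the one carbon flanked by both the carbamate and a benzyloxy group (cooperative direction, fast at −78 °C, so benzylic deprotonation should not compete), and quenching the aryllithium with TMSCl followed by hydrolytic loss of the N-silyl group on work-up should give 6.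

Step 3
Reactants: 6 3,5-bis(benzyloxy)-2-(trimethylsilyl)phenyl N-(propan-2-yl)carbamate
Product: 8 3,5-bis(benzyloxy)-2-(trimethylsilyl)phenyl trifluoromethanesulfonate, via silylphenol 7 (not isolated)
Conditions: DBU, Et2NH, MeCN, 40 °C; then PhNTf2, rt
Reagents that add atoms: N-phenylbis(trifluoromethanesulfonimide), O=S(=O)(N(c1ccccc1)S(=O)(=O)C(F)(F)F)C(F)(F)F
Why: E1cB cleavage of the secondary carbamate (the isocyanate is scavenged by Et2NH as a urea) releases the phenoxide, which is O-triflated in the same pot by a mild sulfonyl-transfer reagent, so the electron-rich arylsilane never meets acid that could protodesilylate it.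

Step 4
Reactants: 9 methyl methoxyacetate; 10 4-(benzyloxy)benzoyl chloride
Product: 13 methyl 3-[4-(benzyloxy)phenyl]-2-methoxy-3-oxopropanoate (racemic), via lithium ester enolate 11 (not isolated), via lithium ketoester enolate 12 (not isolated)
Conditions: 9 (2 equiv), LiN(iPr)2 (2 equiv), THF, −78 °C; then 10, −78 to 0 °C; aq NH4Cl
Reagents that add atoms: none
Why: C-acylation of a preformed lithium ester enolate by an acid chloride (crossed Claisen-type acylation) should give the β-ketoester, the second equivalent of enolate deprotonating the more acidic product and so protecting it from a second acylation.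

Step 5
Reactants: 8 3,5-bis(benzyloxy)-2-(trimethylsilyl)phenyl trifluoromethanesulfonate; 13 methyl 3-[4-(benzyloxy)phenyl]-2-methoxy-3-oxopropanoate
Product: 17 5,7-bis(benzyloxy)-2-[4-(benzyloxy)phenyl]-3-methoxy-4H-chromen-4-one, via cesium enolate 14 (not isolated), via aryne 15 (not isolated), via aryl anion adduct 16 (not isolated)
Conditions: CsF (4 equiv), THF, 65 °C, slow addition of 8 (1.2 equiv)
Reagents that add atoms: none
Why: Proposed new method: CsF desilylates 8 with loss of triflate to give aryne 15 and converts 13 into its chelated cesium enolate 14, whose ketone-derived oxygen adds to the aryne carbon remote from the flanking benzyloxy group (future C8a), placing the aryl anion of 16 on the carbon next to that group (future C4a). The anion then attacks the methyl ester held cis to the aryloxy group and expels methoxide, so ring C closes by a 6-exo-trig addition–elimination at the ester carbonyl (intramolecular acyl substitution). The closest known reaction type is the fluoride-induced annulation of arynes with methyl salicylates to xanthones, in which O-arylation is followed by the same ester acylation of the aryl anion; the known competitor is aryne acyl-alkylation of β-ketoesters, which begins with C-arylation. No stereocentre is created, and the racemic centre of 13 becomes sp2. Two selectivities are needed: the aryne regiochemistry, secured by the inductive pull of the benzyloxy group next to the triple bond, which steers the nucleophile to the distal carbon and stabilizes the ortho anion; and oxygen over carbon attack of the ambident enolate, which the fully substituted, methoxy-bearing enolate carbon (a quaternary centre would have to form) and the loosely bound cesium counterion in THF should favour but do not guarantee. Slow addition of 8 keeps the aryne dilute so that 16 should cyclize faster than it is protonated by bifluoride.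

Step 6
Reactants: 17 5,7-bis(benzyloxy)-2-[4-(benzyloxy)phenyl]-3-methoxy-4H-chromen-4-one
Product: 19 7-(benzyloxy)-2-[4-(benzyloxy)phenyl]-5-hydroxy-3-methoxy-4H-chromen-4-one, via aryloxydichloroborane 18 (not isolated)
Conditions: BCl3 (1.1 equiv), CH2Cl2, −78 °C; then H2O
Reagents that add atoms: none
Why: Chelation-controlled Lewis-acid ether cleavage: BCl3 binds between the C4 carbonyl and the peri 5-oxygen, so only that benzyl group should be lost (as benzyl chloride), while the 7- and 4'-benzyl ethers and the less labile 3-methyl ether remain.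

Step 7
Reactants: 19 7-(benzyloxy)-2-[4-(benzyloxy)phenyl]-5-hydroxy-3-methoxy-4H-chromen-4-one
Product: 20 7-(benzyloxy)-2-[4-(benzyloxy)phenyl]-5-hydroxy-6-iodo-3-methoxy-4H-chromen-4-one
Conditions: BnMe3N·ICl2 (1.05 equiv), CaCO3, CH2Cl2–MeOH, rt
Reagents that add atoms: benzyltrimethylammonium dichloroiodate, C[N+](C)(C)Cc1ccccc1.Cl[I-]Cl
Why: Electrophilic aromatic iodination: in 5-hydroxy-7-alkoxyflavones the free, hydrogen-bonded 5-hydroxyl directs this mild iodine source to the ortho carbon C6 and not to C8, and ring B is deactivated by conjugation with the pyranone.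

Step 8
Reactants: 20 7-(benzyloxy)-2-[4-(benzyloxy)phenyl]-5-hydroxy-6-iodo-3-methoxy-4H-chromen-4-one
Product: 21 5,7-bis(benzyloxy)-2-[4-(benzyloxy)phenyl]-6-iodo-3-methoxy-4H-chromen-4-one
Conditions: BnBr, K2CO3, DMF, 60 °C
Reagents that add atoms: benzyl bromide, BrCc1ccccc1
Why: Williamson etherification of the chelated phenol under forcing carbonate conditions re-caps the 5-oxygen, which prevents cyclization of a free ortho-hydroxyl onto the alkyne (furanoflavone formation) in the coupling and costs no extra step because the ether falls in the final hydrogenation.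

Step 9
Reactants: 21 5,7-bis(benzyloxy)-2-[4-(benzyloxy)phenyl]-6-iodo-3-methoxy-4H-chromen-4-one; 22 2-methylbut-3-yn-2-ol
Product: 23 5,7-bis(benzyloxy)-2-[4-(benzyloxy)phenyl]-6-(3-hydroxy-3-methylbut-1-yn-1-yl)-3-methoxy-4H-chromen-4-one
Conditions: Pd(PPh3)2Cl2 (cat.), CuI (cat.), Et3N, DMF, 70 °C, degassed
Reagents that add atoms: none
Why: Sonogashira coupling of the aryl iodide with the terminal alkyne should install the full C5 side chain, since iodides undergo oxidative addition readily even between two ortho alkoxy groups and the tertiary propargylic alcohol needs no protection.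

Step 10
Reactants: 23 5,7-bis(benzyloxy)-2-[4-(benzyloxy)phenyl]-6-(3-hydroxy-3-methylbut-1-yn-1-yl)-3-methoxy-4H-chromen-4-one
Product: 24 5,7-dihydroxy-6-(3-hydroxy-3-methylbutyl)-2-(4-hydroxyphenyl)-3-methoxy-4H-chromen-4-one (topazolin hydrate)
Conditions: H2 (1 atm), Pd/C, EtOAc–MeOH, rt
Reagents that add atoms: none
Why: Heterogeneous catalytic hydrogenation should saturate the alkyne to the 3-hydroxy-3-methylbutyl chain and hydrogenolyse the three benzyl ethers in the same operation, under neutral conditions that spare the tetrasubstituted C2=C3 bond and do not trigger acid-catalysed cyclization of the tertiary alcohol onto a neighbouring phenol.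

Compound list
1 | 3,5-bis(benzyloxy)phenol | Oc1cc(OCc2ccccc2)cc(OCc2ccccc2)c1 | starting material
2 | 3,5-bis(benzyloxy)phenyl N-(propan-2-yl)carbamate | CC(C)NC(=O)Oc1cc(OCc2ccccc2)cc(OCc2ccccc2)c1 | intermediate
3 | 3,5-bis(benzyloxy)phenyl N-[tert-butyl(dimethyl)silyl]-N-(propan-2-yl)carbamate | CC(C)N(C(=O)Oc1cc(OCc2ccccc2)cc(OCc2ccccc2)c1)[Si](C)(C)C(C)(C)C | intermediate (not isolated)
4 | 2-lithio derivative of 3 (lithium on the carbon between the carbamate and a benzyloxy group) | [Li]c1c(OC(=O)N(C(C)C)[Si](C)(C)C(C)(C)C)cc(OCc2ccccc2)cc1OCc1ccccc1 | intermediate (not isolated)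
5 | 3,5-bis(benzyloxy)-2-(trimethylsilyl)phenyl N-[tert-butyl(dimethyl)silyl]-N-(propan-2-yl)carbamate | CC(C)N(C(=O)Oc1cc(OCc2ccccc2)cc(OCc2ccccc2)c1[Si](C)(C)C)[Si](C)(C)C(C)(C)C | intermediate (not isolated)
6 | 3,5-bis(benzyloxy)-2-(trimethylsilyl)phenyl N-(propan-2-yl)carbamate | CC(C)NC(=O)Oc1cc(OCc2ccccc2)cc(OCc2ccccc2)c1[Si](C)(C)C | intermediate
7 | 3,5-bis(benzyloxy)-2-(trimethylsilyl)phenol (present as its DBU-H phenoxide) | C[Si](C)(C)c1c(O)cc(OCc2ccccc2)cc1OCc1ccccc1 | intermediate (not isolated)
8 | 3,5-bis(benzyloxy)-2-(trimethylsilyl)phenyl trifluoromethanesulfonate | C[Si](C)(C)c1c(OS(=O)(=O)C(F)(F)F)cc(OCc2ccccc2)cc1OCc1ccccc1 | intermediate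
9 | methyl methoxyacetate | COCC(=O)OC | starting material
10 | 4-(benzyloxy)benzoyl chloride | O=C(Cl)c1ccc(OCc2ccccc2)cc1 | starting material
11 | lithium (E)-1,2-dimethoxyethen-1-olate (chelated lithium enolate of 9) | CO/C=C(/OC)O[Li] | intermediate (not isolated)
12 | lithium (E)-enolate of 13 (O–Li cis to the ester) | COC(=O)/C(OC)=C(\O[Li])c1ccc(OCc2ccccc2)cc1 | intermediate (not isolated)
13 | methyl 3-[4-(benzyloxy)phenyl]-2-methoxy-3-oxopropanoate (racemic) | COC(=O)C(OC)C(=O)c1ccc(OCc2ccccc2)cc1 | intermediate
14 | cesium (E)-enolate of 13 (enolate oxygen cis to the ester) | COC(=O)/C(OC)=C(\[O-])c1ccc(OCc2ccccc2)cc1.[Cs+] | intermediate (not isolated)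
15 | 3,5-bis(benzyloxy)benzyne (1,2-didehydro-3,5-bis(benzyloxy)benzene) | C1#CC(OCc2ccccc2)=CC(OCc2ccccc2)=C1 | intermediate (not isolated)
16 | cesium 4,6-bis(benzyloxy)-2-({(1E)-1-[4-(benzyloxy)phenyl]-2,3-dimethoxy-3-oxoprop-1-en-1-yl}oxy)benzen-1-ide | COC(=O)/C(OC)=C(\Oc1cc(OCc2ccccc2)cc(OCc2ccccc2)[c-]1)c1ccc(OCc2ccccc2)cc1.[Cs+] | intermediate (not isolated)
17 | 5,7-bis(benzyloxy)-2-[4-(benzyloxy)phenyl]-3-methoxy-4H-chromen-4-one | COc1c(-c2ccc(OCc3ccccc3)cc2)oc2cc(OCc3ccccc3)cc(OCc3ccccc3)c2c1=O | intermediate
18 | 7-(benzyloxy)-2-[4-(benzyloxy)phenyl]-5-[(dichloroboranyl)oxy]-3-methoxy-4H-chromen-4-one | COc1c(-c2ccc(OCc3ccccc3)cc2)oc2cc(OCc3ccccc3)cc(OB(Cl)Cl)c2c1=O | intermediate (not isolated)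
19 | 7-(benzyloxy)-2-[4-(benzyloxy)phenyl]-5-hydroxy-3-methoxy-4H-chromen-4-one | COc1c(-c2ccc(OCc3ccccc3)cc2)oc2cc(OCc3ccccc3)cc(O)c2c1=O | intermediate
20 | 7-(benzyloxy)-2-[4-(benzyloxy)phenyl]-5-hydroxy-6-iodo-3-methoxy-4H-chromen-4-one | COc1c(-c2ccc(OCc3ccccc3)cc2)oc2cc(OCc3ccccc3)c(I)c(O)c2c1=O | intermediate
21 | 5,7-bis(benzyloxy)-2-[4-(benzyloxy)phenyl]-6-iodo-3-methoxy-4H-chromen-4-one | COc1c(-c2ccc(OCc3ccccc3)cc2)oc2cc(OCc3ccccc3)c(I)c(OCc3ccccc3)c2c1=O | intermediate
22 | 2-methylbut-3-yn-2-ol | CC(C)(O)C#C | starting material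
23 | 5,7-bis(benzyloxy)-2-[4-(benzyloxy)phenyl]-6-(3-hydroxy-3-methylbut-1-yn-1-yl)-3-methoxy-4H-chromen-4-one | COc1c(-c2ccc(OCc3ccccc3)cc2)oc2cc(OCc3ccccc3)c(C#CC(C)(C)O)c(OCc3ccccc3)c2c1=O | intermediate
24 | 5,7-dihydroxy-6-(3-hydroxy-3-methylbutyl)-2-(4-hydroxyphenyl)-3-methoxy-4H-chromen-4-one (topazolin hydrate) | COc1c(-c2ccc(O)cc2)oc2cc(O)c(CCC(C)(C)O)c(O)c2c1=O | target

Total step count: 10. Longest linear sequence: 9 steps (steps 1, 2, 3, 5, 6, 7, 8, 9, 10, from 1 to 24); step 4 is the one-step side branch.

Steps most likely to fail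

Step 5. The ambident enolate may attack the aryne through carbon instead of oxygen and go on to acyl-alkylation, or the aryl anion may be protonated before it reaches the ester. The fallback builds ring C stepwise by known chemistry. It sets out from 8 and 10 and comes back to the route at 17. Treating 8 with methoxyacetic acid and CsF in hot THF should bring about the known insertion of an aryne into the acyl–oxygen bond of a carboxylic acid: O-arylation, then shift of the acyl group from oxygen to the adjacent aryl anion. This should give 1-[2,4-bis(benzyloxy)-6-hydroxyphenyl]-2-methoxyethan-1-one F1, with the acyl group next to the flanking benzyloxy group. A carboxylate has no nucleophilic carbon, so the oxygen-versus-carbon question does not arise. O-Aroylation of F1 with 10 (Et3N, DMAP, CH2Cl2) should give 3,5-bis(benzyloxy)-2-(methoxyacetyl)phenyl 4-(benzyloxy)benzoate F2. Baker–Venkataraman rearrangement with LiN(SiMe3)2 in THF should move the aroyl group to the ketone α-carbon and give 1-[2,4-bis(benzyloxy)-6-hydroxyphenyl]-3-[4-(benzyloxy)phenyl]-2-methoxypropane-1,3-dione F3 (racemic). Acid-catalysed cyclodehydration (TsOH, toluene, 80 °C) should then close the pyranone to 17.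

Step 2. The base may deprotonate a benzylic CH2 of the ethers (leading on to Wittig rearrangement) or the ring carbon between the two benzyloxy groups, or the silyl group may be lost from the very electron-rich ring during acidic work-up. The fallback replaces directed metalation by halogen–lithium exchange. It sets out from 1 and comes back at 8. Bromination of 1 with NBS in CH2Cl2 at −78 °C should give 3,5-bis(benzyloxy)-2-bromophenol F4, to be separated from the 4-bromo isomer. O-Silylation with HMDS in refluxing THF should give [3,5-bis(benzyloxy)-2-bromophenoxy]trimethylsilane F5. With n-BuLi in THF at −100 °C, bromine–lithium exchange (far faster than benzylic deprotonation) and retro-Brook migration of silicon from oxygen to carbon should give lithium 3,5-bis(benzyloxy)-2-(trimethylsilyl)phenoxide F6. Trapping F6 with Tf2O should give 8.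

Step 9. Oxidative addition and transmetalation may be slow at the doubly ortho-substituted, electron-rich C6 iodide, so that alkyne homocoupling or reductive loss of iodine takes over. The fallback forms the C6–side-chain bond as an sp2–sp3 bond by B-alkyl Suzuki–Miyaura coupling. It sets out from 21 and comes back at 24. Hydroboration of 2-methylbut-3-en-2-ol with 9-BBN in THF at rt should give 4-(9-borabicyclo[3.3.1]nonan-9-yl)-2-methylbutan-2-ol F7, since the terminal alkene reacts much faster than the hindered tertiary hydroxyl. Coupling of F7 with 21 (Pd(dppf)Cl2, K3PO4, DMF–H2O, 60 °C) should give 5,7-bis(benzyloxy)-2-[4-(benzyloxy)phenyl]-6-(3-hydroxy-3-methylbutyl)-3-methoxy-4H-chromen-4-one F8. Hydrogenolysis of the three benzyl ethers of F8 (H2, Pd/C, EtOAc–MeOH) should give 24.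

Further compounds
F1 | step 5 | 1-[2,4-bis(benzyloxy)-6-hydroxyphenyl]-2-methoxyethan-1-one | COCC(=O)c1c(O)cc(OCc2ccccc2)cc1OCc1ccccc1
F2 | step 5 | 3,5-bis(benzyloxy)-2-(methoxyacetyl)phenyl 4-(benzyloxy)benzoate | COCC(=O)c1c(OC(=O)c2ccc(OCc3ccccc3)cc2)cc(OCc2ccccc2)cc1OCc1ccccc1
F3 | step 5 | 1-[2,4-bis(benzyloxy)-6-hydroxyphenyl]-3-[4-(benzyloxy)phenyl]-2-methoxypropane-1,3-dione (racemic) | COC(C(=O)c1ccc(OCc2ccccc2)cc1)C(=O)c1c(O)cc(OCc2ccccc2)cc1OCc1ccccc1
F4 | step 2 | 3,5-bis(benzyloxy)-2-bromophenol | Oc1cc(OCc2ccccc2)cc(OCc2ccccc2)c1Br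
F5 | step 2 | [3,5-bis(benzyloxy)-2-bromophenoxy]trimethylsilane | C[Si](C)(C)Oc1cc(OCc2ccccc2)cc(OCc2ccccc2)c1Br
F6 | step 2 | lithium 3,5-bis(benzyloxy)-2-(trimethylsilyl)phenoxide | [Li+].[O-]c1cc(OCc2ccccc2)cc(OCc2ccccc2)c1[Si](C)(C)C
F7 | step 9 | 4-(9-borabicyclo[3.3.1]nonan-9-yl)-2-methylbutan-2-ol | CC(C)(O)CCB1C2CCCC1CCC2
F8 | step 9 | 5,7-bis(benzyloxy)-2-[4-(benzyloxy)phenyl]-6-(3-hydroxy-3-methylbutyl)-3-methoxy-4H-chromen-4-one | COc1c(-c2ccc(OCc3ccccc3)cc2)oc2cc(OCc3ccccc3)c(CCC(C)(C)O)c(OCc3ccccc3)c2c1=O
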